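**Plan**

1. Retrosynthesis (prostanoid locants: ester carbon C1, ring C8–C12, Br on C10, carbinol C12): cut the C12 silyl ether, then C6–C7 (Negishi), then the ring bond C8–C12 together with C7–I, which takes the cyclopentenone back to a 1-ethynylcyclobut-2-en-1-ol; then C8–C9 (acetylide), the carbonyl transposition with C10–Br, and C12–C13 (allylbarium), back to a semisquarate.
2. Enabling feature: ring carbon C9 is a ketone whose α-carbon C8 carries the exocyclic C8=C7 bond and has the fully substituted carbinol C12 as its other ring neighbour. This α-alkylidene ketone is the retron of a semipinacol shift in an alkynyl carbinol; with C9 and C12 tied in a cyclobutene, ring strain drives the shift.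
3. Forward: the four-membered ring is bought as a squarate. The ω-chain is joined, the tertiary carbinol resolved, bromine introduced, the carbonyl transposed and ethyne added. Only then does the five-membered ring arise, by enlargement of the cyclobutene by one carbon; the α-chain is joined last.
4. Stereochemistry: C12 comes from resolution of racemic carbinol 7 on a chiral phase and is carried through the 1,2-shift with retention. 14Z comes from (Z)-octenol through the allylbarium; 7Z from anti addition of migrating carbon and gold across the alkyne, then stereoretentive iodination and coupling; 5E from syn hydrozirconation.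

Key step: step 9

Remark: (Z)-oct-2-en-1-ol (4) is taken as purchased; compounds 11 and 13 are epimer mixtures at a centre that is destroyed later, so their SMILES leave that centre undefined.

Step 1
Reactants: 1 diisopropyl squarate (3,4-diisopropoxycyclobut-3-ene-1,2-dione)
Product: 3 3-isopropoxycyclobut-3-ene-1,2-dione, via hydroxycyclobutenone 2 (not isolated)
Conditions: LiAlH(OtBu)3, THF, −78 °C; then 6 M aq. HCl, CH2Cl2, 23 °C
Reagents that add atoms: water, O
Why: Hydride 1,2-reduction of one squarate carbonyl followed by acid-promoted hydrolysis of the resulting allylic alcohol/enol ether with loss of isopropanol is the standard reduction–hydrolysis route from dialkyl squarates to semisquarates.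

Step 2
Reactants: 4 (Z)-oct-2-en-1-ol
Product: 5 (Z)-1-chlorooct-2-ene
Conditions: N-chlorosuccinimide, Me2S, CH2Cl2, −20 to 0 °C
Reagents that add atoms: N-chlorosuccinimide, O=C1CCC(=O)N1Cl
Why: Corey–Kim chlorination converts an allylic alcohol into the allylic chloride through an alkoxysulfonium salt without allylic shift or loss of the Z geometry.

Step 3
Reactants: 3 3-isopropoxycyclobut-3-ene-1,2-dione; 5 (Z)-1-chlorooct-2-ene
Product: 7 rac-4-hydroxy-3-isopropoxy-4-[(Z)-oct-2-en-1-yl]cyclobut-2-en-1-one, via (Z)-oct-2-enylbarium chloride 6 (not isolated)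
Conditions: BaI2, lithium biphenylide, THF, 23 °C; 5, −78 °C; then 3, −78 °C; aq. NH4Cl
Reagents that add atoms: none
Why: Allylbarium reagents made at −78 °C add to carbonyl groups at their α-carbon with retention of olefin geometry (α-selective allylbarium addition), and they should attack the ketone next to the alkoxy-bearing ring carbon because the other carbonyl is a deactivated vinylogous ester; the new carbinol centre forms as a racemate.

Step 4
Reactants: 7 rac-4-hydroxy-3-isopropoxy-4-[(Z)-oct-2-en-1-yl]cyclobut-2-en-1-one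
Product: 8 (R)-4-hydroxy-3-isopropoxy-4-[(Z)-oct-2-en-1-yl]cyclobut-2-en-1-one
Conditions: preparative supercritical-fluid chromatography, amylose tris(3,5-dimethylphenylcarbamate) phase, CO2/iPrOH, 35 °C
Reagents that add atoms: none
Why: Resolution by chromatography on a chiral stationary phase should separate the enantiomers of this UV-active, hydrogen-bond-donating carbinol; the configuration is to be assigned on bromide 10 by anomalous dispersion, and the unwanted enantiomer can be racemised through its achiral 2-hydroxycyclobutane-1,3-dione (enol ether hydrolysis and re-etherification) and resolved again.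

Step 5
Reactants: 8 (R)-4-hydroxy-3-isopropoxy-4-[(Z)-oct-2-en-1-yl]cyclobut-2-en-1-one
Product: 9 (R)-3-isopropoxy-4-[(Z)-oct-2-en-1-yl]-4-(triethylsilyloxy)cyclobut-2-en-1-one
Conditions: Et3SiOTf, 2,6-lutidine, CH2Cl2, −78 to 0 °C
Reagents that add atoms: triethylsilyl trifluoromethanesulfonate, CC[Si](CC)(CC)OS(=O)(=O)C(F)(F)F
Why: Silyl ether protection of the tertiary alcohol with a silyl triflate and a hindered base keeps the oxygen from forming an alkoxide in step 8 and from adding to the activated alkyne in step 9.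

Step 6
Reactants: 9 (R)-3-isopropoxy-4-[(Z)-oct-2-en-1-yl]-4-(triethylsilyloxy)cyclobut-2-en-1-one
Product: 10 (R)-2-bromo-3-isopropoxy-4-[(Z)-oct-2-en-1-yl]-4-(triethylsilyloxy)cyclobut-2-en-1-one
Conditions: N-bromosuccinimide, CH2Cl2, 0 °C, dark
Reagents that add atoms: N-bromosuccinimide, O=C1CCC(=O)N1Br
Why: Electrophilic α-bromination of a vinylogous ester: the α-carbon of the β-alkoxy enone is the nucleophilic site and should react far faster than the isolated Z-alkene in an aprotic solvent in the dark.

Step 7
Reactants: 10 (R)-2-bromo-3-isopropoxy-4-[(Z)-oct-2-en-1-yl]-4-(triethylsilyloxy)cyclobut-2-en-1-one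
Product: 12 (S)-2-bromo-4-[(Z)-oct-2-en-1-yl]-4-(triethylsilyloxy)cyclobut-2-en-1-one, via cyclobutenol 11 (not isolated)
Conditions: NaBH4, CeCl3·7H2O, MeOH, −40 °C; then 1 M aq. HCl, THF, 0 °C
Reagents that add atoms: water, O
Why: Stork–Danheiser transposition: Luche 1,2-reduction of the vinylogous ester carbonyl and acid hydrolysis of the β-hydroxy enol ether move the carbonyl to the former alkoxy carbon and leave the bromine on the α-carbon of the new enone, without touching the silyloxy-bearing centre.

Step 8
Reactants: 12 (S)-2-bromo-4-[(Z)-oct-2-en-1-yl]-4-(triethylsilyloxy)cyclobut-2-en-1-one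
Product: 13 (4S)-2-bromo-1-ethynyl-4-[(Z)-oct-2-en-1-yl]-4-(triethylsilyloxy)cyclobut-2-en-1-ol (C1 epimers)
Conditions: HC≡CMgBr, THF, −78 °C; sat. aq. NH4Cl at −78 °C; work-up and chromatography below 0 °C
Reagents that add atoms: ethynylmagnesium bromide, C#C[Mg]Br
Why: 1,2-Addition of an alkynyl Grignard reagent to the strained cyclobutenone carbonyl; attack anti to the silyloxy group should favour the epimer with cis oxygens, which is also the one less prone to conrotatory ring opening, and the new centre needs no control because it becomes the ketone in step 9.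

Step 9
Reactants: 13 (4S)-2-bromo-1-ethynyl-4-[(Z)-oct-2-en-1-yl]-4-(triethylsilyloxy)cyclobut-2-en-1-ol
Product: 14 (4S,5Z)-2-bromo-5-(iodomethylidene)-4-[(Z)-oct-2-en-1-yl]-4-(triethylsilyloxy)cyclopent-2-en-1-one
Conditions: (Ph3P)AuNTf2 (3 mol %), N-iodosuccinimide (1.2 equiv), CH2Cl2, −30 to 0 °C, dark
Reagents that add atoms: N-iodosuccinimide, O=C1CCC(=O)N1I
Why: Proposed new method: the cationic monovalent-gold catalyst binds the terminal alkyne of 13, the strained ring bond between the carbinol carbon and the silyloxy-bearing carbon shifts to the inner alkyne carbon anti to gold while the carbinol becomes the ketone (semipinacol shift), and N-iodosuccinimide then replaces gold on the vinylgold with retention. The closest known reactions are the monovalent-gold-catalysed ring enlargement of 1-alkynylcyclobutanols to 2-alkylidenecyclopentanones, which ends in protodeauration, and the iododeauration of vinylgold intermediates by N-iodosuccinimide. The five-membered ring is closed by a 1,2-shift of a ring carbon, an enlargement of the four-membered ring by one carbon and not a cyclisation of a chain. No new stereocentre is formed and the carbinol centre of 13 is destroyed, so both epimers converge; the migrating carbon keeps its configuration because the shift is suprafacial, and the anti relation of migrating carbon and gold fixes the new exocyclic double bond with iodine on the carbonyl side (Z). The step needs migration of the sp3 ring carbon and not of the bromovinyl carbon, which the higher migratory aptitude of the oxygen-bearing tertiary carbon and the strain of a bridged transition state through the ring alkene should secure, and it needs activation of the alkyne ahead of the Z-alkene, which the alkynophilic catalyst provides. π-Activation must also outrun C–H iodination of the alkyne and protonation of the vinylgold, for which low temperature, a non-basic counter-ion and an excess of N-iodosuccinimide are chosen.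

Step 10
Reactants: 14 (4S,5Z)-2-bromo-5-(iodomethylidene)-4-[(Z)-oct-2-en-1-yl]-4-(triethylsilyloxy)cyclopent-2-en-1-one; 15 methyl hex-5-ynoate
Product: 18 methyl (5E,7Z)-7-[(2S)-4-bromo-2-[(Z)-oct-2-en-1-yl]-5-oxo-2-(triethylsilyloxy)cyclopent-3-en-1-ylidene]hept-5-enoate, via alkenylzirconocene chloride 16 (not isolated), via alkenylzinc chloride 17 (not isolated)
Conditions: 15, Cp2Zr(H)Cl, THF, 23 °C; ZnCl2, 0 °C; then 14, Pd(PPh3)4 (5 mol %), 0 to 23 °C
Reagents that add atoms: none
Why: Syn, anti-Markovnikov hydrozirconation of the terminal alkyne gives the (E)-alkenylzirconium, zinc chloride transmetalates it, and Negishi coupling with the β-iodoenone should proceed with retention at both alkenyl carbons, the C–I bond reacting with zerovalent palladium well before the C–Br bond.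

Step 11
Reactants: 18 methyl (5E,7Z)-7-[(2S)-4-bromo-2-[(Z)-oct-2-en-1-yl]-5-oxo-2-(triethylsilyloxy)cyclopent-3-en-1-ylidene]hept-5-enoate
Product: 19 methyl (5E,7Z)-7-[(2S)-4-bromo-2-hydroxy-2-[(Z)-oct-2-en-1-yl]-5-oxocyclopent-3-en-1-ylidene]hept-5-enoate
Conditions: HF·pyridine, pyridine, THF, 0 °C
Reagents that add atoms: none
Why: Desilylation of the tertiary triethylsilyl ether with buffered HF·pyridine is mild enough for the cross-conjugated bromodienone and the tertiary allylic alcohol.

**Compound list**

1 | diisopropyl squarate (3,4-diisopropoxycyclobut-3-ene-1,2-dione) | CC(C)OC1=C(OC(C)C)C(=O)C1=O | starting material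
2 | 4-hydroxy-2,3-diisopropoxycyclobut-2-en-1-one (racemic) | CC(C)OC1=C(OC(C)C)C(O)C1=O | intermediate
3 | 3-isopropoxycyclobut-3-ene-1,2-dione | CC(C)OC1=CC(=O)C1=O | intermediate
4 | (Z)-oct-2-en-1-ol | CCCCC/C=C\CO | starting material
5 | (Z)-1-chlorooct-2-ene | CCCCC/C=C\CCl | intermediate
6 | (Z)-oct-2-en-1-ylbarium chloride | CCCCC/C=C\C[Ba]Cl | intermediate
7 | rac-4-hydroxy-3-isopropoxy-4-[(Z)-oct-2-en-1-yl]cyclobut-2-en-1-one | CCCCC/C=C\CC1(O)C(=O)C=C1OC(C)C | intermediate
8 | (R)-4-hydroxy-3-isopropoxy-4-[(Z)-oct-2-en-1-yl]cyclobut-2-en-1-one | CCCCC/C=C\C[C@]1(O)C(=O)C=C1OC(C)C | intermediate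
9 | (R)-3-isopropoxy-4-[(Z)-oct-2-en-1-yl]-4-(triethylsilyloxy)cyclobut-2-en-1-one | CCCCC/C=C\C[C@]1(O[Si](CC)(CC)CC)C(=O)C=C1OC(C)C | intermediate
10 | (R)-2-bromo-3-isopropoxy-4-[(Z)-oct-2-en-1-yl]-4-(triethylsilyloxy)cyclobut-2-en-1-one | CCCCC/C=C\C[C@]1(O[Si](CC)(CC)CC)C(=O)C(Br)=C1OC(C)C | intermediate
11 | (4S)-2-bromo-3-isopropoxy-4-[(Z)-oct-2-en-1-yl]-4-(triethylsilyloxy)cyclobut-2-en-1-ol (C1 epimers) | CCCCC/C=C\C[C@]1(O[Si](CC)(CC)CC)C(O)C(Br)=C1OC(C)C | intermediate
12 | (S)-2-bromo-4-[(Z)-oct-2-en-1-yl]-4-(triethylsilyloxy)cyclobut-2-en-1-one | CCCCC/C=C\C[C@]1(O[Si](CC)(CC)CC)C=C(Br)C1=O | intermediate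
13 | (4S)-2-bromo-1-ethynyl-4-[(Z)-oct-2-en-1-yl]-4-(triethylsilyloxy)cyclobut-2-en-1-ol (C1 epimers) | CCCCC/C=C\C[C@]1(O[Si](CC)(CC)CC)C=C(Br)C1(O)C#C | intermediate
14 | (4S,5Z)-2-bromo-5-(iodomethylidene)-4-[(Z)-oct-2-en-1-yl]-4-(triethylsilyloxy)cyclopent-2-en-1-one | CCCCC/C=C\C[C@]1(O[Si](CC)(CC)CC)C=C(Br)C(=O)/C1=C\I | intermediate
15 | methyl hex-5-ynoate | C#CCCCC(=O)OC | starting material
16 | chlorobis(cyclopentadienyl)[(1E)-6-methoxy-6-oxohex-1-en-1-yl]zirconium | COC(=O)CCC/C=C/[Zr](Cl)(C1C=CC=C1)C1C=CC=C1 | intermediate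
17 | [(1E)-6-methoxy-6-oxohex-1-en-1-yl]zinc chloride | COC(=O)CCC/C=C/[Zn]Cl | intermediate
18 | methyl (5E,7Z)-7-[(2S)-4-bromo-2-[(Z)-oct-2-en-1-yl]-5-oxo-2-(triethylsilyloxy)cyclopent-3-en-1-ylidene]hept-5-enoate | CCCCC/C=C\C[C@]1(O[Si](CC)(CC)CC)C=C(Br)C(=O)/C1=C\C=C\CCCC(=O)OC | intermediate
19 | methyl (5E,7Z)-7-[(2S)-4-bromo-2-hydroxy-2-[(Z)-oct-2-en-1-yl]-5-oxocyclopent-3-en-1-ylidene]hept-5-enoate | CCCCC/C=C\C[C@]1(O)C=C(Br)C(=O)/C1=C\C=C\CCCC(=O)OC | target

Total step count: 11. Longest linear sequence: 10 steps (1 → 3 → 7 → 8 → 9 → 10 → 12 → 13 → 14 → 18 → 19).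

**Steps most likely to fail**

Step 9 (proposed new method). The vinylgold may be protonated before it is iodinated. The terminal C–H may be iodinated before the ring enlarges, which would put iodine on the other side of the new double bond. The cyclobutenol may also open before gold engages it. The fallback uses known reactions only and sets out from 13. Sonogashira coupling (PdCl2(PPh3)2, CuI, iPr2NH, THF, 0 °C) with methyl (E)-6-iodohex-5-enoate F1, made from 15 by hydrozirconation with Cp2Zr(H)Cl and iodinolysis, would give the enynyl carbinol methyl (5E)-8-[(4S)-2-bromo-1-hydroxy-4-[(Z)-oct-2-en-1-yl]-4-(triethylsilyloxy)cyclobut-2-en-1-yl]oct-5-en-7-ynoate F2. The established monovalent-gold-catalysed ring enlargement of 1-alkynylcyclobutanols with protodeauration ((Ph3P)AuNTf2, CH2Cl2, −20 °C) should then give the 7E isomer methyl (5E,7E)-7-[(2S)-4-bromo-2-[(Z)-oct-2-en-1-yl]-5-oxo-2-(triethylsilyloxy)cyclopent-3-en-1-ylidene]hept-5-enoate F3, with the chain on the side of the migrated carbon. Photochemical E/Z equilibration of the cross-conjugated dienone (365 nm, benzene), HPLC separation and recycling of F3 bring the route back at 18.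

Step 8. The cyclobutenyl alkoxide, or the neutral carbinol on warming, may undergo conrotatory electrocyclic ring opening (fastest for the epimer with trans oxygens), and conjugate addition may compete. The fallback avoids the alkynyl carbinol and sets out from 12. Lewis-acid-promoted homologation with Me3SiCHN2 (BF3·OEt2, CH2Cl2, −78 °C) should insert one carbon between the carbonyl and the silyloxy-bearing carbon to give (4S)-2-bromo-4-[(Z)-oct-2-en-1-yl]-4-(triethylsilyloxy)-5-(trimethylsilyl)cyclopent-2-en-1-one F4. Protodesilylation (1 M HCl, THF) gives (R)-2-bromo-4-[(Z)-oct-2-en-1-yl]-4-(triethylsilyloxy)cyclopent-2-en-1-one F5. Its kinetic lithium enolate (LiN(iPr)2, THF, −78 °C) is added to methyl (E)-7-oxohept-5-enoate F6, prepared from methyl 5-oxopentanoate and (triphenylphosphoranylidene)acetaldehyde, to give the aldol methyl (5E)-7-[(2R)-4-bromo-2-[(Z)-oct-2-en-1-yl]-5-oxo-2-(triethylsilyloxy)cyclopent-3-en-1-yl]-7-hydroxyhept-5-enoate F7. Mesylation and elimination (MsCl, Et3N, then DBU) should give 18 together with its 7E isomer (identical with F3), from which 18 is separated by HPLC; the route is rejoined at 18.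

Step 3. The allylbarium may lose α-regioselectivity or Z geometry through metallotropic equilibration before it adds, or it may deprotonate or add twice to the dione. The fallback sets out from 3. Barbier allylation with indium and allyl bromide (THF/H2O) gives rac-4-allyl-4-hydroxy-3-isopropoxycyclobut-2-en-1-one F8. Silylation (Et3SiOTf, 2,6-lutidine) gives rac-4-allyl-3-isopropoxy-4-(triethylsilyloxy)cyclobut-2-en-1-one F9. Lemieux–Johnson cleavage of the terminal alkene (OsO4 cat., NaIO4, 2,6-lutidine, dioxane/H2O) gives rac-2-[2-isopropoxy-4-oxo-1-(triethylsilyloxy)cyclobut-2-en-1-yl]acetaldehyde F10. A salt-free Wittig reaction with hexylidenetriphenylphosphorane (hexyltriphenylphosphonium bromide, NaN(SiMe3)2, THF, −78 °C) gives rac-3-isopropoxy-4-[(Z)-oct-2-en-1-yl]-4-(triethylsilyloxy)cyclobut-2-en-1-one F11, which is resolved on the chiral phase of step 4 to rejoin the route at 9.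

**Further compounds**

F1 | step 9 | methyl (E)-6-iodohex-5-enoate | COC(=O)CCC/C=C/I
F2 | step 9 | methyl (5E)-8-[(4S)-2-bromo-1-hydroxy-4-[(Z)-oct-2-en-1-yl]-4-(triethylsilyloxy)cyclobut-2-en-1-yl]oct-5-en-7-ynoate (C1 epimers) | CCCCC/C=C\C[C@]1(O[Si](CC)(CC)CC)C=C(Br)C1(O)C#C/C=C/CCCC(=O)OC
F3 | step 9 | methyl (5E,7E)-7-[(2S)-4-bromo-2-[(Z)-oct-2-en-1-yl]-5-oxo-2-(triethylsilyloxy)cyclopent-3-en-1-ylidene]hept-5-enoate | CCCCC/C=C\C[C@]1(O[Si](CC)(CC)CC)C=C(Br)C(=O)/C1=C/C=C/CCCC(=O)OC
F4 | step 8 | (4S)-2-bromo-4-[(Z)-oct-2-en-1-yl]-4-(triethylsilyloxy)-5-(trimethylsilyl)cyclopent-2-en-1-one (C5 epimers) | CCCCC/C=C\C[C@]1(O[Si](CC)(CC)CC)C=C(Br)C(=O)C1[Si](C)(C)C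
F5 | step 8 | (R)-2-bromo-4-[(Z)-oct-2-en-1-yl]-4-(triethylsilyloxy)cyclopent-2-en-1-one | CCCCC/C=C\C[C@]1(O[Si](CC)(CC)CC)C=C(Br)C(=O)C1
F6 | step 8 | methyl (E)-7-oxohept-5-enoate | COC(=O)CCC/C=C/C=O
F7 | step 8 | methyl (5E)-7-[(2R)-4-bromo-2-[(Z)-oct-2-en-1-yl]-5-oxo-2-(triethylsilyloxy)cyclopent-3-en-1-yl]-7-hydroxyhept-5-enoate (epimers at C7 and ring C1) | CCCCC/C=C\C[C@]1(O[Si](CC)(CC)CC)C=C(Br)C(=O)C1C(O)/C=C/CCCC(=O)OC
F8 | step 3 | rac-4-allyl-4-hydroxy-3-isopropoxycyclobut-2-en-1-one | C=CCC1(O)C(=O)C=C1OC(C)C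
F9 | step 3 | rac-4-allyl-3-isopropoxy-4-(triethylsilyloxy)cyclobut-2-en-1-one | C=CCC1(O[Si](CC)(CC)CC)C(=O)C=C1OC(C)C
F10 | step 3 | rac-2-[2-isopropoxy-4-oxo-1-(triethylsilyloxy)cyclobut-2-en-1-yl]acetaldehyde | O=CCC1(O[Si](CC)(CC)CC)C(=O)C=C1OC(C)C
F11 | step 3 | rac-3-isopropoxy-4-[(Z)-oct-2-en-1-yl]-4-(triethylsilyloxy)cyclobut-2-en-1-one | CCCCC/C=C\CC1(O[Si](CC)(CC)CC)C(=O)C=C1OC(C)C
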